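(The earlier runs and the new flask were generated by integration on assumed constants; the scatter is artificial.)

Divide the isomer of the product by the target, both as fractions of the substrate charged, line by line in the earlier runs. Work in base-ten logarithms, and use the winter run, whose readings are the larger.

common to all: coupling partner 11.4 mM
- noon: substrate 6 mM; protic impurity 0.60 mM; run made earlier
- winter: substrate 9 mM; protic impurity 0.60 mM; run made earlier
- flask: substrate 12 mM; protic impurity 0.600 mM; time 8.0 d

- noon (time / d: isomer of the product / %, target / %): 0.333: 10.5, 6.9; 1.04: 8.9, 6.9; 1.67: 8.8, 6.4; 3.00: 9.1, 6.5; 4.00: 8.9, 7.0; 5.00: 8.7, 6.7; 6.00: 9.2, 6.8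
- winter (time / d: isomer of the product / %, target / %): 0.500: 26.2, 19.7; 0.833: 26.6, 19.4; 1.25: 25.8, 19.6; 1.67: 26.3, 19.5; 3.00: 26.5, 19.5; 4.00: 25.9, 19.3; 6.00: 26.0, 19.4

(standard deviation of a reading: 0.3 percentage points)

1. ratio of isomer of the product to target at 5.0 min
2. ratio of isomer of the product to target at 4.0 h
3. ratio of isomer of the product to target at 8.0 d
4. which of isomer of the product and target there is more of at 8.0 d

Highest isomer reading over lowest target reading bounds the winter logarithm from above; lowest over highest bounds it from below; all readings pooled give the centre:

above: 0.139
below: 0.117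
centre: 0.128

Call the centre the tilt, the logarithm of the late isomer-to-target ratio. Pooling shrinks scatter by the root of the number of readings, 2.65 here; claim only a factor 2, so tighten the bounds:

band: 0.123 to 0.134, a ratio of 1.33 to 1.36

The noon run, from its second reading on, gives 0.124, above the lower edge and below the upper , with 6 mM of substrate against 9 mM in winter. So carry the band to the flask, charged with 12 mM, at 8.0 d, and expect the isomer ahead, since the lower edge is above zero. Commit to nothing at 5.0 min or 4.0 h: the readings begin later, at 0.333 d.

The forecast gives 1.3, 1.05 and 0.4 at these times, its last lying below the band, with target ahead after a “drift towards the thermodynamic ratio”.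

The flask gives 0.126, 1.27 and 1.33, a passage from kinetic to thermodynamic control, with a final tilt of 0.124, inside the band . In the flask, isomer of the product leads with 26.7% against 20.0% of target, and the two stand level at 0.0861 d, so sample early to watch the crossing.

    substrate + coupling partner → intermediate + released group (k = 0.310 L mol⁻¹ s⁻¹)
    intermediate ⇌ target (K = 1.50, k = 0.00320 s⁻¹)
    intermediate ⇌ isomer of the product (K = 2.00, k = 2.80 × 10⁻⁴ s⁻¹)
    substrate → decomposition product (k = 9.00 × 10⁻⁷ s⁻¹)
    coupling partner + target → over-reaction product (k = 0.220 L mol⁻¹ s⁻¹)
    coupling partner + protic impurity → quenched reagent (k = 0.830 L mol⁻¹ s⁻¹)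

Hold the same band against the neighbouring flask, charged with 0.15 mM of protic impurity instead of 0.600 mM. That flask gives 1.33 at 8.0 d, a tilt of 0.124, again above the lower edge and below the upper ; the loss of coupling partner to quenched reagent makes no difference to this ratio. Its target stands at 20.2% and its over-reaction product at 16.6%.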